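**Retrosynthetic overview**

- Ring numbering used throughout: C1 carries the benzylic carbon C7, C2 and C3 carry bromine, C4 the sulfated oxygen, C5 the free hydroxyl and C6 hydrogen; the target has no stereocentre. The strategy rests on the two C–Br bonds standing on the neighbouring ring carbons C2 and C3, which can both be formed in one event by adding a Br–Br equivalent across a C2≡C3 aryne.
- Disconnections, backwards: the two O–S bonds (C4–O on the aldehyde, C7–O after reduction); then C2–Br and C3–Br to the aryne; then the aryne to a C2-silyl C3-triflate, whose silicon is placed by carbamate-directed lithiation at the C3 phenol of protected 3,4,5-trihydroxybenzaldehyde (1).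
- Rings: the benzene ring is bought with its three oxygens and C7 in place. The only rings formed are two protecting acetals (the benzodioxole ketal in step 1, the dioxolane in step 2), and both are opened again in step 7.

Key step: step 6

Assumption: the target is drawn as the free bis(hydrogen sulfate). The route carries the sulfates as tetrabutylammonium salts and frees the acid only in the last step, cold and dilute, because aryl hydrogen sulfates hydrolyse under their own acidity.

**Route**

Step 1
Reactants: 1 3,4,5-trihydroxybenzaldehyde; 2 2,2-dimethoxypropane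
Product: 3 7-hydroxy-2,2-dimethyl-1,3-benzodioxole-5-carbaldehyde
Conditions: TsOH (cat.), toluene, reflux (MeOH removed through 4 Å MS); dilute aq. HCl wash
Reagents that add atoms: none
Why: Acid-catalysed transketalisation (acetonide formation) can only bridge two neighbouring phenols, so one five-membered ketal forms and the third hydroxyl stays free, either adjacent pair giving the same product by the symmetry of 1, and the acid wash returns any aldehyde that was acetalised in passing.

Step 2
Reactants: 3 7-hydroxy-2,2-dimethyl-1,3-benzodioxole-5-carbaldehyde; 4 ethylene glycol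
Product: 5 6-(1,3-dioxolan-2-yl)-2,2-dimethyl-1,3-benzodioxol-4-ol
Conditions: PPTS (cat.), benzene, reflux, Dean–Stark
Reagents that add atoms: none
Why: Acid-catalysed acetalisation with azeotropic removal of water masks the aldehyde as a 1,3-dioxolane that tolerates the alkyllithium of step 4, and the weak acid PPTS should leave the aryl ketal in place.

Step 3
Reactants: 5 6-(1,3-dioxolan-2-yl)-2,2-dimethyl-1,3-benzodioxol-4-ol; 6 isopropyl isocyanate
Product: 7 6-(1,3-dioxolan-2-yl)-2,2-dimethyl-1,3-benzodioxol-4-yl N-isopropylcarbamate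
Conditions: Et3N (cat.), CH2Cl2, rt
Reagents that add atoms: none
Why: Base-catalysed addition of the phenol to the isocyanate (carbamoylation) installs the directing group for ortho-lithiation under conditions that leave both acetals untouched.

Step 4
Reactants: 7 6-(1,3-dioxolan-2-yl)-2,2-dimethyl-1,3-benzodioxol-4-yl N-isopropylcarbamate
Product: 11 6-(1,3-dioxolan-2-yl)-2,2-dimethyl-5-(trimethylsilyl)-1,3-benzodioxol-4-yl N-isopropylcarbamate, via N-silyl carbamate 8 (not isolated), via aryllithium 9 (not isolated), via N,C-bis-silyl carbamate 10 (not isolated)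
Conditions: TMSOTf, TMEDA, Et2O, 0 °C to rt; n-BuLi, TMEDA, −78 °C; TMSCl, −78 °C to rt; MeOH, aq. NH4Cl
Reagents that add atoms: chlorotrimethylsilane, C[Si](C)(C)Cl
Why: Directed ortho-metalation: after N-silylation in the flask the carbamate steers lithiation to its only free ortho position C2, which is also flanked by the dioxolane, TMSCl traps the aryllithium at −78 °C before an anionic Fries shift can set in, and methanol removes the labile N-silyl group.

Step 5
Reactants: 11 6-(1,3-dioxolan-2-yl)-2,2-dimethyl-5-(trimethylsilyl)-1,3-benzodioxol-4-yl N-isopropylcarbamate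
Product: 13 6-(1,3-dioxolan-2-yl)-2,2-dimethyl-5-(trimethylsilyl)-1,3-benzodioxol-4-yl trifluoromethanesulfonate, via silylphenol 12 (not isolated)
Conditions: DBU, Et2NH, MeCN, 40 °C; then PhNTf2, rt
Reagents that add atoms: N-phenylbis(trifluoromethanesulfonimide), O=S(=O)(N(c1ccccc1)S(=O)(=O)C(F)(F)F)C(F)(F)F
Why: DBU-promoted E1cB loss of isopropyl isocyanate (scavenged by Et2NH as a urea) frees the phenoxide, which is triflated in the same flask by PhNTf2, the usual one-pot conversion of ortho-silylaryl carbamates into ortho-silylaryl triflates.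

Step 6
Reactants: 13 6-(1,3-dioxolan-2-yl)-2,2-dimethyl-5-(trimethylsilyl)-1,3-benzodioxol-4-yl trifluoromethanesulfonate
Product: 15 2-(6,7-dibromo-2,2-dimethyl-1,3-benzodioxol-5-yl)-1,3-dioxolane, via aryne 14 (not isolated)
Conditions: Li2CuBr4 (from CuBr2 + 2 LiBr, excess), CsF, MeCN, rt, slow addition of 13
Reagents that add atoms: copper dibromide, Br[Cu]Br; lithium bromide, [Li+].[Br-]
Why: Proposed new method: fluoride attacks silicon in 13, triflate leaves from the neighbouring carbon and the C2≡C3 aryne 14 forms; a bromide of the bromocuprate then adds to one aryne carbon while copper takes the other (bromocupration), and the aryl–copper bond is cleaved by bromine transfer from a second divalent copper bromide, two divalent coppers ending as CuBr. The closest known reaction type is the vicinal dihalogenation of arynes released from ortho-silylaryl triflates, established as insertion into the I–I bond of I2, together with copper-mediated aryne difunctionalisations that run through ortho-substituted arylcopper species; what is untested is the bromocuprate as the Br–Br equivalent. No ring is closed and no stereocentre is created, the step only forms the C2–Br and C3–Br bonds. No regiocontrol is needed, because both aryne carbons receive bromine and the unlike neighbours (the C1 dioxolane and the C4 ketal oxygen) cannot lead to isomers. The selectivity that is needed is chemoselectivity: aryne capture must outrun ipso-bromodesilylation of 13, bromination at C6 and protonation of a bromoaryl anion to a monobromide. This should be secured by the weakly electrophilic cuprate in place of Br2, by the triflate that deactivates 13, by a dry aprotic medium, and by adding 13 slowly to an excess of the copper reagent so that the aryne always meets bromide and divalent copper together.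

Step 7
Reactants: 15 2-(6,7-dibromo-2,2-dimethyl-1,3-benzodioxol-5-yl)-1,3-dioxolane
Product: 16 2,3-dibromo-4,5-dihydroxybenzaldehyde
Conditions: TFA/H2O (9:1), rt
Reagents that add atoms: water, O
Why: Acid-catalysed acetal hydrolysis opens the benzylic dioxolane quickly and the aryl ketal more slowly, while the aryl bromides and the aldehyde are inert to aqueous TFA.

Step 8
Reactants: 16 2,3-dibromo-4,5-dihydroxybenzaldehyde
Product: 18 tetrabutylammonium 2,3-dibromo-4-formyl-6-hydroxyphenyl sulfate, via tetrabutylammonium phenoxide 17 (not isolated)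
Conditions: Bu4NOH (1.0 equiv), MeOH, 0 °C, evaporate; SO3·NMe3, DMF, 40 °C, argon
Reagents that add atoms: sulfur trioxide–trimethylamine complex, C[N+](C)(C)S(=O)(=O)[O-]; tetrabutylammonium hydroxide, CCCC[N+](CCCC)(CCCC)CCCC.[OH-]
Why: O-Sulfation of a phenoxide by a sulfur trioxide–amine complex: one equivalent of base deprotonates only the C4 hydroxyl, which is para to the formyl group and ortho to bromine and so by far the more acidic, and the single phenoxide present is the site that takes up SO3.

Step 9
Reactants: 18 tetrabutylammonium 2,3-dibromo-4-formyl-6-hydroxyphenyl sulfate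
Product: 19 tetrabutylammonium 6-acetoxy-2,3-dibromo-4-formylphenyl sulfate
Conditions: Ac2O, pyridine, DMAP (cat.), CH2Cl2, 0 °C to rt
Reagents that add atoms: acetic anhydride, CC(=O)OC(C)=O
Why: Standard nucleophile-catalysed acylation of the one remaining phenol, the sulfate monoester anion being inert to the anhydride.

Step 10
Reactants: 19 tetrabutylammonium 6-acetoxy-2,3-dibromo-4-formylphenyl sulfate
Product: 20 tetrabutylammonium 6-acetoxy-2,3-dibromo-4-(hydroxymethyl)phenyl sulfate
Conditions: NaBH4, EtOH/CH2Cl2, 0 °C, short reaction time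
Reagents that add atoms: none
Why: Borohydride reduction of the aryl aldehyde at 0 °C is much faster than attack on the aryl acetate, as in the reduction of acetylated hydroxybenzaldehydes, and the sulfate salt and the aryl bromides are inert to NaBH4.

Step 11
Reactants: 20 tetrabutylammonium 6-acetoxy-2,3-dibromo-4-(hydroxymethyl)phenyl sulfate
Product: 22 bis(tetrabutylammonium) 5-acetoxy-2,3-dibromo-4-(sulfonatooxy)benzyl sulfate, via pyridinium tetrabutylammonium disulfate 21 (not isolated)
Conditions: SO3·pyridine, DMF, 0 °C to rt; then Bu4NOH (aq., to pH 7), CH2Cl2 extraction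
Reagents that add atoms: sulfur trioxide–pyridine complex, [O-]S(=O)(=O)[n+]1ccccc1; tetrabutylammonium hydroxide, CCCC[N+](CCCC)(CCCC)CCCC.[OH-]
Why: O-Sulfation of a primary alcohol, the only free hydroxyl in 20, by SO3·pyridine, followed by exchange of the pyridinium counter-ion for tetrabutylammonium so that the disulfate can be extracted and purified.

Step 12
Reactants: 22 bis(tetrabutylammonium) 5-acetoxy-2,3-dibromo-4-(sulfonatooxy)benzyl sulfate
Product: 23 bis(tetrabutylammonium) 2,3-dibromo-5-hydroxy-4-(sulfonatooxy)benzyl sulfate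
Conditions: NH3 (7 M in MeOH), 0 °C to rt
Reagents that add atoms: none
Why: Ammonolysis of the aryl acetate, an activated ester, proceeds at room temperature, whereas sulfate monoester anions are stable to amines and no quinone methide can form because the phenol set free is meta to the benzylic carbon.

Step 13
Reactants: 23 bis(tetrabutylammonium) 2,3-dibromo-5-hydroxy-4-(sulfonatooxy)benzyl sulfate
Product: 24 2,3-dibromo-5-hydroxy-4-(sulfooxy)benzyl hydrogen sulfate
Conditions: sulfonic acid resin (H+ form), H2O, 0–4 °C; freeze-dry at once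
Reagents that add atoms: none
Why: Cation exchange on a strongly acidic resin replaces both tetrabutylammonium ions by protons, and cold, dilute handling with immediate freeze-drying should limit the acid-catalysed hydrolysis to which aryl hydrogen sulfates are prone.

**Compound list**

1 | 3,4,5-trihydroxybenzaldehyde | O=Cc1cc(O)c(O)c(O)c1 | starting material
2 | 2,2-dimethoxypropane | COC(C)(C)OC | starting material
3 | 7-hydroxy-2,2-dimethyl-1,3-benzodioxole-5-carbaldehyde | O=Cc1cc(O)c2OC(C)(C)Oc2c1 | intermediate
4 | ethylene glycol | OCCO | starting material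
5 | 6-(1,3-dioxolan-2-yl)-2,2-dimethyl-1,3-benzodioxol-4-ol | Oc1cc(C2OCCO2)cc2OC(C)(C)Oc12 | intermediate
6 | isopropyl isocyanate | CC(C)N=C=O | starting material
7 | 6-(1,3-dioxolan-2-yl)-2,2-dimethyl-1,3-benzodioxol-4-yl N-isopropylcarbamate | CC(C)NC(=O)Oc1cc(C2OCCO2)cc2OC(C)(C)Oc12 | intermediate
8 | 6-(1,3-dioxolan-2-yl)-2,2-dimethyl-1,3-benzodioxol-4-yl N-isopropyl-N-(trimethylsilyl)carbamate | CC(C)N([Si](C)(C)C)C(=O)Oc1cc(C2OCCO2)cc2OC(C)(C)Oc12 | intermediate
9 | 6-(1,3-dioxolan-2-yl)-5-lithio-2,2-dimethyl-1,3-benzodioxol-4-yl N-isopropyl-N-(trimethylsilyl)carbamate | CC(C)N([Si](C)(C)C)C(=O)Oc1c([Li])c(C2OCCO2)cc2OC(C)(C)Oc12 | intermediate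
10 | 6-(1,3-dioxolan-2-yl)-2,2-dimethyl-5-(trimethylsilyl)-1,3-benzodioxol-4-yl N-isopropyl-N-(trimethylsilyl)carbamate | CC(C)N([Si](C)(C)C)C(=O)Oc1c([Si](C)(C)C)c(C2OCCO2)cc2OC(C)(C)Oc12 | intermediate
11 | 6-(1,3-dioxolan-2-yl)-2,2-dimethyl-5-(trimethylsilyl)-1,3-benzodioxol-4-yl N-isopropylcarbamate | CC(C)NC(=O)Oc1c([Si](C)(C)C)c(C2OCCO2)cc2OC(C)(C)Oc12 | intermediate
12 | 6-(1,3-dioxolan-2-yl)-2,2-dimethyl-5-(trimethylsilyl)-1,3-benzodioxol-4-ol | C[Si](C)(C)c1c(C2OCCO2)cc2OC(C)(C)Oc2c1O | intermediate
13 | 6-(1,3-dioxolan-2-yl)-2,2-dimethyl-5-(trimethylsilyl)-1,3-benzodioxol-4-yl trifluoromethanesulfonate | C[Si](C)(C)c1c(C2OCCO2)cc2OC(C)(C)Oc2c1OS(=O)(=O)C(F)(F)F | intermediate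
14 | 2-(6,7-didehydro-2,2-dimethyl-1,3-benzodioxol-5-yl)-1,3-dioxolane (C2≡C3 aryne) | C1(C2OCCO2)=CC3=C(C#C1)OC(C)(C)O3 | intermediate
15 | 2-(6,7-dibromo-2,2-dimethyl-1,3-benzodioxol-5-yl)-1,3-dioxolane | Brc1c(C2OCCO2)cc2OC(C)(C)Oc2c1Br | intermediate
16 | 2,3-dibromo-4,5-dihydroxybenzaldehyde | O=Cc1cc(O)c(O)c(Br)c1Br | intermediate
17 | tetrabutylammonium 2,3-dibromo-4-formyl-6-hydroxyphenolate | O=Cc1cc(O)c([O-])c(Br)c1Br.CCCC[N+](CCCC)(CCCC)CCCC | intermediate
18 | tetrabutylammonium 2,3-dibromo-4-formyl-6-hydroxyphenyl sulfate | O=Cc1cc(O)c(OS(=O)(=O)[O-])c(Br)c1Br.CCCC[N+](CCCC)(CCCC)CCCC | intermediate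
19 | tetrabutylammonium 6-acetoxy-2,3-dibromo-4-formylphenyl sulfate | CC(=O)Oc1cc(C=O)c(Br)c(Br)c1OS(=O)(=O)[O-].CCCC[N+](CCCC)(CCCC)CCCC | intermediate
20 | tetrabutylammonium 6-acetoxy-2,3-dibromo-4-(hydroxymethyl)phenyl sulfate | CC(=O)Oc1cc(CO)c(Br)c(Br)c1OS(=O)(=O)[O-].CCCC[N+](CCCC)(CCCC)CCCC | intermediate
21 | pyridinium tetrabutylammonium 5-acetoxy-2,3-dibromo-4-(sulfonatooxy)benzyl sulfate | CC(=O)Oc1cc(COS(=O)(=O)[O-])c(Br)c(Br)c1OS(=O)(=O)[O-].CCCC[N+](CCCC)(CCCC)CCCC.c1cc[nH+]cc1 | intermediate
22 | bis(tetrabutylammonium) 5-acetoxy-2,3-dibromo-4-(sulfonatooxy)benzyl sulfate | CC(=O)Oc1cc(COS(=O)(=O)[O-])c(Br)c(Br)c1OS(=O)(=O)[O-].CCCC[N+](CCCC)(CCCC)CCCC.CCCC[N+](CCCC)(CCCC)CCCC | intermediate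
23 | bis(tetrabutylammonium) 2,3-dibromo-5-hydroxy-4-(sulfonatooxy)benzyl sulfate | Oc1cc(COS(=O)(=O)[O-])c(Br)c(Br)c1OS(=O)(=O)[O-].CCCC[N+](CCCC)(CCCC)CCCC.CCCC[N+](CCCC)(CCCC)CCCC | intermediate
24 | 2,3-dibromo-5-hydroxy-4-(sulfooxy)benzyl hydrogen sulfate | O=S(=O)(O)OCc1cc(O)c(OS(=O)(=O)O)c(Br)c1Br | target

**Totals**

Total step count: 13. Longest linear sequence: 13 steps (1 to 24).

**Steps most likely to fail**

Step 6 (Proposed new method). The cuprate may not capture the aryne cleanly: a bromoaryl anion may be protonated to a monobromide, fluoride may add to the aryne or be bound by copper so that aryne release stalls, and the copper salt may cleave the C–Si bond or brominate C6 before the aryne forms. The fallback takes the same aryne through established chemistry in two operations. Setting out from 13, the aryne is released with KF and 18-crown-6 in THF in the presence of hexamethylditin and a zerovalent palladium catalyst made from Pd(OAc)2 and tert-octyl isocyanide. Palladium-catalysed insertion of the aryne into the Sn–Sn bond should give 2-[2,2-dimethyl-6,7-bis(trimethylstannyl)-1,3-benzodioxol-5-yl]-1,3-dioxolane F1. Br2 (2 equiv) in CH2Cl2 at −78 °C then replaces both stannyl groups by ipso-bromodestannylation, which is far faster than bromination of a ring C–H, and the route is rejoined at 15.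

Step 8. Sulfation may fail to discriminate between the two phenolic oxygens or may occur twice, and the catechol mono-anion may be oxidised by air. The fallback protects C5–O first, using nucleophilicity in place of acidity. Setting out from 16, NaH (2.1 equiv) in DMF at 0 °C forms disodium 3,4-dibromo-5-formylbenzene-1,2-diolate F2. Its more basic C5 phenoxide, not conjugated to the aldehyde and not flanked by bromine, should take one equivalent of allyl bromide and give, after acidification, 5-(allyloxy)-2,3-dibromo-4-hydroxybenzaldehyde F3. Only the C4 hydroxyl is then free, so the sulfation site is fixed: Bu4NOH gives tetrabutylammonium 6-(allyloxy)-2,3-dibromo-4-formylphenolate F4, and SO3·NMe3 in DMF gives tetrabutylammonium 6-(allyloxy)-2,3-dibromo-4-formylphenyl sulfate F5. NaBH4 reduction should give tetrabutylammonium 6-(allyloxy)-2,3-dibromo-4-(hydroxymethyl)phenyl sulfate F6. SO3·pyridine gives pyridinium tetrabutylammonium 5-(allyloxy)-2,3-dibromo-4-(sulfonatooxy)benzyl sulfate F7, which Bu4NOH converts into bis(tetrabutylammonium) 5-(allyloxy)-2,3-dibromo-4-(sulfonatooxy)benzyl sulfate F8. Deallylation with Pd(PPh3)4 (cat.) and morpholine in THF at rt, where zerovalent palladium should not yet insert into the hindered aryl bromides, rejoins the route at 23.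

Step 4. Lithiation may go to C6 (between the dioxolane and the ketal oxygen) or to the acetal C–H, the lithiated carbamate may undergo anionic Fries rearrangement before it is silylated, and the dioxolane may be lost in work-up. The fallback places silicon by halogen–metal exchange and a retro-Brook shift instead of by deprotonation. Setting out from 3, amine-mediated ortho-bromination of the phenol (NBS, cat. i-Pr2NH, CH2Cl2, 0 °C) should give 6-bromo-7-hydroxy-2,2-dimethyl-1,3-benzodioxole-5-carbaldehyde F9. The aldehyde is masked as in step 2 to give 5-bromo-6-(1,3-dioxolan-2-yl)-2,2-dimethyl-1,3-benzodioxol-4-ol F10, and hexamethyldisilazane silylates the phenol to [5-bromo-6-(1,3-dioxolan-2-yl)-2,2-dimethyl-1,3-benzodioxol-4-yl]oxy(trimethyl)silane F11. n-BuLi in THF at −78 °C then effects bromine–lithium exchange and the shift of silicon from oxygen to C2, giving lithium 6-(1,3-dioxolan-2-yl)-2,2-dimethyl-5-(trimethylsilyl)-1,3-benzodioxol-4-olate F12. This is triflated in the same flask with PhNTf2 and rejoins the route at 13, bypassing steps 3 to 5.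

**Further compounds**

F1 | step 6 | 2-[2,2-dimethyl-6,7-bis(trimethylstannyl)-1,3-benzodioxol-5-yl]-1,3-dioxolane | C[Sn](C)(C)c1c(C2OCCO2)cc2OC(C)(C)Oc2c1[Sn](C)(C)C
F2 | step 8 | disodium 3,4-dibromo-5-formylbenzene-1,2-diolate | O=Cc1cc([O-])c([O-])c(Br)c1Br.[Na+].[Na+]
F3 | step 8 | 5-(allyloxy)-2,3-dibromo-4-hydroxybenzaldehyde | O=Cc1cc(OCC=C)c(O)c(Br)c1Br
F4 | step 8 | tetrabutylammonium 6-(allyloxy)-2,3-dibromo-4-formylphenolate | C=CCOc1cc(C=O)c(Br)c(Br)c1[O-].CCCC[N+](CCCC)(CCCC)CCCC
F5 | step 8 | tetrabutylammonium 6-(allyloxy)-2,3-dibromo-4-formylphenyl sulfate | C=CCOc1cc(C=O)c(Br)c(Br)c1OS(=O)(=O)[O-].CCCC[N+](CCCC)(CCCC)CCCC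
F6 | step 8 | tetrabutylammonium 6-(allyloxy)-2,3-dibromo-4-(hydroxymethyl)phenyl sulfate | C=CCOc1cc(CO)c(Br)c(Br)c1OS(=O)(=O)[O-].CCCC[N+](CCCC)(CCCC)CCCC
F7 | step 8 | pyridinium tetrabutylammonium 5-(allyloxy)-2,3-dibromo-4-(sulfonatooxy)benzyl sulfate | C=CCOc1cc(COS(=O)(=O)[O-])c(Br)c(Br)c1OS(=O)(=O)[O-].CCCC[N+](CCCC)(CCCC)CCCC.c1cc[nH+]cc1
F8 | step 8 | bis(tetrabutylammonium) 5-(allyloxy)-2,3-dibromo-4-(sulfonatooxy)benzyl sulfate | C=CCOc1cc(COS(=O)(=O)[O-])c(Br)c(Br)c1OS(=O)(=O)[O-].CCCC[N+](CCCC)(CCCC)CCCC.CCCC[N+](CCCC)(CCCC)CCCC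
F9 | step 4 | 6-bromo-7-hydroxy-2,2-dimethyl-1,3-benzodioxole-5-carbaldehyde | O=Cc1cc2OC(C)(C)Oc2c(O)c1Br
F10 | step 4 | 5-bromo-6-(1,3-dioxolan-2-yl)-2,2-dimethyl-1,3-benzodioxol-4-ol | Oc1c(Br)c(C2OCCO2)cc2OC(C)(C)Oc12
F11 | step 4 | [5-bromo-6-(1,3-dioxolan-2-yl)-2,2-dimethyl-1,3-benzodioxol-4-yl]oxy(trimethyl)silane | C[Si](C)(C)Oc1c(Br)c(C2OCCO2)cc2OC(C)(C)Oc12
F12 | step 4 | lithium 6-(1,3-dioxolan-2-yl)-2,2-dimethyl-5-(trimethylsilyl)-1,3-benzodioxol-4-olate | [Li+].[O-]c1c([Si](C)(C)C)c(C2OCCO2)cc2OC(C)(C)Oc12
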